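**Retrosynthetic overview**

1. The exocyclic methylene comes last (Mannich/elimination) from the trans-fused hydroxy lactone 26, and the five-membered lactone ring comes from the macrocyclic β-hydroxy ketone 23 by 1,3-syn reduction and lactonization.
2. Key disconnection: the bond between the ring CH2 and the C(CH3)(OH) carbon of the 14-membered ring, made by an intramolecular zinc-enolate (Reformatsky-type) aldol of the acyclic bromomethyl ketone/α-chloro methyl ketone 20. Metal insertion reverses the polarity of the bromomethyl carbon, so two electrophilic carbons are joined.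
3. Enabling feature: in the 14-membered carbocycle this CH2 sits between two oxygen-bearing carbons (the lactone O–CH and the tertiary carbinol, a 1,3-dioxygen aldol pattern), and the carbinol carbon is next to the CHCl carbon. It can therefore be the carbonyl of an α-chloro ketone that is strongly electrophilic and whose C–Cl centre steers the addition (Cornforth).
4. Diketone 20 is built on geranyl bromide: Evans alkylation (ring-fusion centre), SeO2 allylic oxidation and copper-catalysed three-carbon extension (both E-alkenes kept), organocatalytic α-chlorination (C–Cl centre), then diazo ketone to bromomethyl ketone.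
5. Ring order: 14-membered carbocycle (step 10), then the γ-lactone (step 11), then the α-methylene group.

Key step: step 10

Assumption: the enantiomer of 2,5-diphenylpyrrolidine used in step 7 is the one that gives the (S)-2-chloro aldehyde; its sense would be confirmed on a model aldehyde first.

**Route**

Step 1
Reactants: 1 (R)-4-benzyl-1,3-oxazolidin-2-one; 2 methyl 4-chloro-4-oxobutanoate
Product: 3 methyl 4-[(4R)-4-benzyl-2-oxo-1,3-oxazolidin-3-yl]-4-oxobutanoate
Conditions: Et3N, DMAP (cat.), CH2Cl2, 0 → 23 °C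
Reagents that add atoms: none
Why: N-acylation of the oxazolidinone by the acid chloride under DMAP catalysis should give the imide that carries the Evans auxiliary needed for the ring-fusion centre, and no stereocentre is formed.

Step 2
Reactants: 3 methyl 4-[(4R)-4-benzyl-2-oxo-1,3-oxazolidin-3-yl]-4-oxobutanoate; 4 geranyl bromide
Product: 6 methyl (3R,5E)-3-[(4R)-4-benzyl-2-oxo-1,3-oxazolidine-3-carbonyl]-6,10-dimethylundeca-5,9-dienoate, via sodium enolate 5 (not isolated)
Conditions: NaN(SiMe3)2, THF, −78 °C; then 4, −78 → −40 °C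
Reagents that add atoms: none
Why: Evans asymmetric alkylation, in which the chelated sodium (Z)-enolate forms at the more acidic imide α-carbon and the allylic bromide attacks the face opposite the benzyl group, should set the (3R) centre that becomes the ring-fusion carbon.

Step 3
Reactants: 6 methyl (3R,5E)-3-[(4R)-4-benzyl-2-oxo-1,3-oxazolidine-3-carbonyl]-6,10-dimethylundeca-5,9-dienoate
Product: 7 methyl (3R,5E,9E)-3-[(4R)-4-benzyl-2-oxo-1,3-oxazolidine-3-carbonyl]-11-hydroxy-6,10-dimethylundeca-5,9-dienoate
Conditions: SeO2 (0.5 equiv), t-BuOOH, salicylic acid (cat.), CH2Cl2, 0 → 23 °C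
Reagents that add atoms: selenium dioxide O=[Se]=O; tert-butyl hydroperoxide CC(C)(C)OO
Why: Selenium dioxide allylic oxidation (ene reaction then [2,3]-sigmatropic shift) should hydroxylate the (E)-methyl group of the terminal isopropylidene unit, the least hindered trisubstituted alkene, and so give the (E)-allylic alcohol.

Step 4
Reactants: 7 methyl (3R,5E,9E)-3-[(4R)-4-benzyl-2-oxo-1,3-oxazolidine-3-carbonyl]-11-hydroxy-6,10-dimethylundeca-5,9-dienoate
Product: 8 methyl (3R,5E,9E)-3-[(4R)-4-benzyl-2-oxo-1,3-oxazolidine-3-carbonyl]-11-bromo-6,10-dimethylundeca-5,9-dienoate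
Conditions: CBr4, PPh3, CH2Cl2, 0 °C
Reagents that add atoms: carbon tetrabromide BrC(Br)(Br)Br
Why: Appel bromination of the primary allylic alcohol runs under neutral conditions and should proceed without allylic transposition or loss of the E geometry.

Step 5
Reactants: 8 methyl (3R,5E,9E)-3-[(4R)-4-benzyl-2-oxo-1,3-oxazolidine-3-carbonyl]-11-bromo-6,10-dimethylundeca-5,9-dienoate; 9 2-(2-bromoethyl)-1,3-dioxolane
Product: 11 methyl (3R,5E,9E)-3-[(4R)-4-benzyl-2-oxo-1,3-oxazolidine-3-carbonyl]-13-(1,3-dioxolan-2-yl)-6,10-dimethyltrideca-5,9-dienoate, via Grignard reagent 10 (not isolated)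
Conditions: 9, Mg, THF, 23 °C; then 8, Li2CuCl4 (5 mol %), THF, −78 → −30 °C
Reagents that add atoms: none
Why: Copper-catalysed cross-coupling of the alkyl Grignard reagent with the primary allylic bromide should take place at the unsubstituted allylic terminus with retention of the E alkene and, at −78 °C, faster than addition to the imide or ester carbonyl groups.

Step 6
Reactants: 11 methyl (3R,5E,9E)-3-[(4R)-4-benzyl-2-oxo-1,3-oxazolidine-3-carbonyl]-13-(1,3-dioxolan-2-yl)-6,10-dimethyltrideca-5,9-dienoate
Product: 14 (2R,4E,8E)-2-(2-methoxy-2-oxoethyl)-5,9-dimethyl-13-oxotrideca-4,8-dienoic acid, via lithium peroxycarboxylate 12 (not isolated), via acetal acid 13 (not isolated)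
Conditions: LiOH, H2O2, THF/H2O, 0 °C; Na2SO3; then 2 M HCl, THF, 23 °C
Reagents that add atoms: hydrogen peroxide OO; water O
Why: Hydroperoxide cleavage of the Evans imide attacks the exocyclic carbonyl selectively (methyl ester and stereocentre untouched), sulfite reduces the peracid salt before acidification so that the alkenes are not epoxidized, and aqueous acid then hydrolyses the dioxolane to the aldehyde.

Step 7
Reactants: 14 (2R,4E,8E)-2-(2-methoxy-2-oxoethyl)-5,9-dimethyl-13-oxotrideca-4,8-dienoic acid
Product: 16 (2R,4E,8E,12S)-12-chloro-13-hydroxy-2-(2-methoxy-2-oxoethyl)-5,9-dimethyltetradeca-4,8-dienoic acid (both C-13 epimers), via chloro aldehyde 15 (not isolated)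
Conditions: NCS, 2,5-diphenylpyrrolidine (10 mol %), CH2Cl2, 0 °C; filtration through silica; then MeMgBr (3.5 equiv), THF, −78 °C; 1 M HCl
Reagents that add atoms: N-chlorosuccinimide O=C1CCC(=O)N1Cl; methylmagnesium bromide C[Mg]Br
Why: Enamine-catalysed α-chlorination of the aldehyde should set the (S)-C–Cl centre under catalyst control, and the configurationally labile chloro aldehyde is trapped at once by Grignard addition at −78 °C (carboxylate and ester inert), the carbinol centre formed being a mixture that is erased by the oxidation in step 9.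

Step 8
Reactants: 16 (2R,4E,8E,12S)-12-chloro-13-hydroxy-2-(2-methoxy-2-oxoethyl)-5,9-dimethyltetradeca-4,8-dienoic acid
Product: 19 methyl (3R,5E,9E,13S)-3-(2-bromoacetyl)-13-chloro-14-hydroxy-6,10-dimethylpentadeca-5,9-dienoate, via mixed anhydride 17 (not isolated), via diazo ketone 18 (not isolated)
Conditions: i-BuOCOCl, N-methylmorpholine, THF, −20 °C; CH2N2, Et2O, 0 °C; then 48% aq HBr, 0 °C
Reagents that add atoms: diazomethane C=[N+]=[N-]; hydrogen bromide Br
Why: Acylation of diazomethane by the mixed anhydride (the diazo ketone synthesis of the Arndt–Eistert sequence) followed by hydrobromination of the diazo ketone should give the bromomethyl ketone regiospecifically under non-basic conditions that leave the chlorohydrin and the α-stereocentre intact.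

Step 9
Reactants: 19 methyl (3R,5E,9E,13S)-3-(2-bromoacetyl)-13-chloro-14-hydroxy-6,10-dimethylpentadeca-5,9-dienoate
Product: 20 methyl (3R,5E,9E,13S)-3-(2-bromoacetyl)-13-chloro-6,10-dimethyl-14-oxopentadeca-5,9-dienoate
Conditions: Dess–Martin periodinane, CH2Cl2, 0 → 23 °C
Reagents that add atoms: none
Why: Dess–Martin oxidation of the secondary alcohol under neutral conditions should give the α-chloro methyl ketone without epimerization of the C–Cl centre and converges both carbinol epimers.

Step 10
Reactants: 20 methyl (3R,5E,9E,13S)-3-(2-bromoacetyl)-13-chloro-6,10-dimethyl-14-oxopentadeca-5,9-dienoate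
Product: 23 methyl 2-[(1R,3E,7E,11S,12R)-11-chloro-12-hydroxy-4,8,12-trimethyl-14-oxocyclotetradeca-3,7-dien-1-yl]acetate, via zinc enolate 21 (not isolated), via zinc aldolate 22 (not isolated)
Conditions: Zn dust (Me3SiCl-activated, 10 equiv), THF, 20 °C, slow addition of 20 (final 0.002 M); then sat. aq NH4Cl, 0 °C
Reagents that add atoms: none
Why: Proposed new method: zerovalent zinc should insert into the primary C–Br bond of the bromoacetyl group much faster than into the secondary C–Cl bond, giving the regiodefined zinc enolate 21, whose CH2 carbon then adds to the carbonyl of the chloro ketone terminus (zinc aldolate 22), so that a formerly electrophilic carbon is united with a second electrophilic carbon. The closest known reaction types are the intramolecular Reformatsky macrocyclization of ω-bromoacyl aldehydes and the zinc-mediated crossed aldol addition of α-bromo ketones to ketones; the ketone-donor/α-chloro-ketone-acceptor pair in a macrocyclic closure is what has not been shown. The 14-membered ring closes in the 14-exo-trig mode (the acceptor C=O lies outside the new ring), helped by the two E-trisubstituted alkenes, which restrict the tether. The new quaternary carbinol centre is set by 1,2-induction from the adjacent (S)-C–Cl centre in the Cornforth arrangement (C=O and C–Cl antiperiplanar), the enolate passing the hydrogen and not the CH2 chain of that carbon, which should give the (12R)-alcohol anti to chlorine. The step needs chemoselectivity (C–Br over C–Cl insertion; addition to the chloro ketone and not to the ester, to the donor ketone or to a second molecule), which is secured by the higher electrophilicity of the α-chloro ketone, the low basicity of the zinc enolate (no enolization, no epoxide closure of the zinc alkoxide at 20 °C) and high dilution.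

Step 11
Reactants: 23 methyl 2-[(1R,3E,7E,11S,12R)-11-chloro-12-hydroxy-4,8,12-trimethyl-14-oxocyclotetradeca-3,7-dien-1-yl]acetate
Product: 26 (3aR,5E,9E,13S,14R,15aS)-13-chloro-14-hydroxy-6,10,14-trimethyl-3a,4,7,8,11,12,13,14,15,15a-decahydrocyclotetradeca[b]furan-2(3H)-one (trans-fused hydroxy lactone), via boron chelate 24 (not isolated), via syn-diol ester 25 (not isolated)
Conditions: Et2BOMe, THF/MeOH (4:1), −78 °C; NaBH4, −78 °C; MeOH, 23 °C; then PPTS (cat.), CH2Cl2, 23 °C
Reagents that add atoms: none
Why: Narasaka–Prasad reduction, in which external hydride attacks the diethylboron chelate of the β-hydroxy ketone, should give the 1,3-syn diol (new (14S)-carbinol, both ring bonds equatorial on the six-membered chelate), after which the secondary hydroxyl closes the trans-fused γ-lactone on the neighbouring methyl ester (5-exo-trig).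

Step 12
Reactants: 26 trans-fused hydroxy lactone
Product: 27 14-O-trimethylsilyl ether of 26
Conditions: N-(trimethylsilyl)imidazole, CH2Cl2, 23 °C
Reagents that add atoms: N-(trimethylsilyl)imidazole C[Si](C)(C)n1ccnc1
Why: Silylation of the tertiary alcohol masks the chlorohydrin so that the strong base of step 13 cannot close it to an epoxide.

Step 13
Reactants: 27 14-O-trimethylsilyl ether of 26
Product: 29 3-[(dimethylamino)methyl] derivative of 27 (both C-3 epimers), via lithium enolate 28 (not isolated)
Conditions: LiN(i-Pr)2, THF, −78 °C; then Eschenmoser's salt, −78 → −20 °C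
Reagents that add atoms: N,N-dimethylmethyleneiminium iodide C=[N+](C)C.[I-]
Why: Mannich reaction of the lactone lithium enolate with the iminium salt should install the aminomethyl group at the α-carbon, and the uncontrolled α-centre is destroyed in step 14.

Step 14
Reactants: 29 3-[(dimethylamino)methyl] derivative of 27
Product: 31 14-O-trimethylsilyl ether of the target, via ammonium iodide 30 (not isolated)
Conditions: MeI, THF, 23 °C; then NaHCO3, H2O/CH2Cl2, 23 °C
Reagents that add atoms: none
Why: Quaternization of the amine followed by mild base-induced β-elimination of trimethylamine (Hofmann-type) should give the exocyclic α-methylene lactone without touching the protected chlorohydrin.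

Step 15
Reactants: 31 14-O-trimethylsilyl ether of the target
Product: 32 (3aR,5E,9E,13S,14R,15aS)-13-chloro-14-hydroxy-6,10,14-trimethyl-3-methylidene-3a,4,7,8,11,12,13,14,15,15a-decahydrocyclotetradeca[b]furan-2(3H)-one (CNP0247658.1)
Conditions: PPTS (cat.), MeOH, 0 → 23 °C
Reagents that add atoms: none
Why: Acid-catalysed methanolysis should remove the labile tertiary trimethylsilyl ether without affecting the chlorohydrin, the alkenes or the α-methylene lactone.

**Compound list**

1 | (R)-4-benzyl-1,3-oxazolidin-2-one | O=C1N[C@H](Cc2ccccc2)CO1 | starting material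
2 | methyl 4-chloro-4-oxobutanoate | COC(=O)CCC(Cl)=O | starting material
3 | methyl 4-[(4R)-4-benzyl-2-oxo-1,3-oxazolidin-3-yl]-4-oxobutanoate | COC(=O)CCC(=O)N1[C@H](Cc2ccccc2)COC1=O | intermediate
4 | geranyl bromide, (2E)-1-bromo-3,7-dimethylocta-2,6-diene | CC(C)=CCC/C(C)=C/CBr | starting material
5 | sodium (Z)-enolate of 3 | [Na+].COC(=O)C/C=C(\[O-])N1[C@H](Cc2ccccc2)COC1=O | intermediate
6 | methyl (3R,5E)-3-[(4R)-4-benzyl-2-oxo-1,3-oxazolidine-3-carbonyl]-6,10-dimethylundeca-5,9-dienoate | COC(=O)C[C@@H](C/C=C(C)/CCC=C(C)C)C(=O)N1[C@H](Cc2ccccc2)COC1=O | intermediate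
7 | methyl (3R,5E,9E)-3-[(4R)-4-benzyl-2-oxo-1,3-oxazolidine-3-carbonyl]-11-hydroxy-6,10-dimethylundeca-5,9-dienoate | COC(=O)C[C@@H](C/C=C(C)/CC/C=C(C)/CO)C(=O)N1[C@H](Cc2ccccc2)COC1=O | intermediate
8 | methyl (3R,5E,9E)-3-[(4R)-4-benzyl-2-oxo-1,3-oxazolidine-3-carbonyl]-11-bromo-6,10-dimethylundeca-5,9-dienoate | COC(=O)C[C@@H](C/C=C(C)/CC/C=C(C)/CBr)C(=O)N1[C@H](Cc2ccccc2)COC1=O | intermediate
9 | 2-(2-bromoethyl)-1,3-dioxolane | BrCCC1OCCO1 | starting material
10 | [2-(1,3-dioxolan-2-yl)ethyl]magnesium bromide | Br[Mg]CCC1OCCO1 | intermediate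
11 | methyl (3R,5E,9E)-3-[(4R)-4-benzyl-2-oxo-1,3-oxazolidine-3-carbonyl]-13-(1,3-dioxolan-2-yl)-6,10-dimethyltrideca-5,9-dienoate | COC(=O)C[C@@H](C/C=C(C)/CC/C=C(C)/CCCC1OCCO1)C(=O)N1[C@H](Cc2ccccc2)COC1=O | intermediate
12 | lithium (2R,4E,8E)-12-(1,3-dioxolan-2-yl)-2-(2-methoxy-2-oxoethyl)-5,9-dimethyldodeca-4,8-dieneperoxoate | [Li+].COC(=O)C[C@@H](C/C=C(C)/CC/C=C(C)/CCCC1OCCO1)C(=O)O[O-] | intermediate
13 | (2R,4E,8E)-12-(1,3-dioxolan-2-yl)-2-(2-methoxy-2-oxoethyl)-5,9-dimethyldodeca-4,8-dienoic acid | COC(=O)C[C@@H](C/C=C(C)/CC/C=C(C)/CCCC1OCCO1)C(=O)O | intermediate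
14 | (2R,4E,8E)-2-(2-methoxy-2-oxoethyl)-5,9-dimethyl-13-oxotrideca-4,8-dienoic acid | COC(=O)C[C@@H](C/C=C(C)/CC/C=C(C)/CCCC=O)C(=O)O | intermediate
15 | (2R,4E,8E,12S)-12-chloro-2-(2-methoxy-2-oxoethyl)-5,9-dimethyl-13-oxotrideca-4,8-dienoic acid | COC(=O)C[C@@H](C/C=C(C)/CC/C=C(C)/CC[C@H](Cl)C=O)C(=O)O | intermediate
16 | (2R,4E,8E,12S)-12-chloro-13-hydroxy-2-(2-methoxy-2-oxoethyl)-5,9-dimethyltetradeca-4,8-dienoic acid (both C-13 epimers) | COC(=O)C[C@@H](C/C=C(C)/CC/C=C(C)/CC[C@H](Cl)C(C)O)C(=O)O | intermediate
17 | isobutyl carbonic mixed anhydride of 16 | COC(=O)C[C@@H](C/C=C(C)/CC/C=C(C)/CC[C@H](Cl)C(C)O)C(=O)OC(=O)OCC(C)C | intermediate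
18 | methyl (3R,5E,9E,13S)-13-chloro-3-(2-diazoacetyl)-14-hydroxy-6,10-dimethylpentadeca-5,9-dienoate | COC(=O)C[C@@H](C/C=C(C)/CC/C=C(C)/CC[C@H](Cl)C(C)O)C(=O)C=[N+]=[N-] | intermediate
19 | methyl (3R,5E,9E,13S)-3-(2-bromoacetyl)-13-chloro-14-hydroxy-6,10-dimethylpentadeca-5,9-dienoate | COC(=O)C[C@@H](C/C=C(C)/CC/C=C(C)/CC[C@H](Cl)C(C)O)C(=O)CBr | intermediate
20 | methyl (3R,5E,9E,13S)-3-(2-bromoacetyl)-13-chloro-6,10-dimethyl-14-oxopentadeca-5,9-dienoate | COC(=O)C[C@@H](C/C=C(C)/CC/C=C(C)/CC[C@H](Cl)C(C)=O)C(=O)CBr | intermediate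
21 | bromozinc enolate of 20 (O-zinc enolate of the former bromoacetyl group) | COC(=O)C[C@@H](C/C=C(C)/CC/C=C(C)/CC[C@H](Cl)C(C)=O)C(=C)O[Zn]Br | intermediate
22 | bromozinc alkoxide (aldolate) of 23 | COC(=O)C[C@H]1C/C=C(C)/CC/C=C(C)/CC[C@H](Cl)[C@](C)(O[Zn]Br)CC1=O | intermediate
23 | methyl 2-[(1R,3E,7E,11S,12R)-11-chloro-12-hydroxy-4,8,12-trimethyl-14-oxocyclotetradeca-3,7-dien-1-yl]acetate | COC(=O)C[C@H]1C/C=C(C)/CC/C=C(C)/CC[C@H](Cl)[C@](C)(O)CC1=O | intermediate
24 | 12-O-diethylboryl chelate of 23 | COC(=O)C[C@H]1C/C=C(C)/CC/C=C(C)/CC[C@H](Cl)[C@](C)(OB(CC)CC)CC1=O | intermediate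
25 | methyl 2-[(1R,3E,7E,11S,12R,14S)-11-chloro-12,14-dihydroxy-4,8,12-trimethylcyclotetradeca-3,7-dien-1-yl]acetate | COC(=O)C[C@H]1C/C=C(C)/CC/C=C(C)/CC[C@H](Cl)[C@](C)(O)C[C@@H]1O | intermediate
26 | (3aR,5E,9E,13S,14R,15aS)-13-chloro-14-hydroxy-6,10,14-trimethyl-3a,4,7,8,11,12,13,14,15,15a-decahydrocyclotetradeca[b]furan-2(3H)-one | O=C1O[C@H]2C[C@@](C)(O)[C@@H](Cl)CC/C(C)=C/CC/C(C)=C/C[C@@H]2C1 | intermediate
27 | 14-O-trimethylsilyl ether of 26 | O=C1O[C@H]2C[C@@](C)(O[Si](C)(C)C)[C@@H](Cl)CC/C(C)=C/CC/C(C)=C/C[C@@H]2C1 | intermediate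
28 | lithium enolate of 27 | [Li]OC1O[C@H]2C[C@@](C)(O[Si](C)(C)C)[C@@H](Cl)CC/C(C)=C/CC/C(C)=C/C[C@@H]2C=1 | intermediate
29 | 3-[(dimethylamino)methyl] derivative of 27 (both C-3 epimers) | O=C1O[C@H]2C[C@@](C)(O[Si](C)(C)C)[C@@H](Cl)CC/C(C)=C/CC/C(C)=C/C[C@@H]2C1CN(C)C | intermediate
30 | N-methyl ammonium iodide of 29 | [I-].O=C1O[C@H]2C[C@@](C)(O[Si](C)(C)C)[C@@H](Cl)CC/C(C)=C/CC/C(C)=C/C[C@@H]2C1C[N+](C)(C)C | intermediate
31 | 14-O-trimethylsilyl ether of the target | C=C1C(=O)O[C@H]2C[C@@](C)(O[Si](C)(C)C)[C@@H](Cl)CC/C(C)=C/CC/C(C)=C/C[C@H]12 | intermediate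
32 | CNP0247658.1, (3aR,5E,9E,13S,14R,15aS)-13-chloro-14-hydroxy-6,10,14-trimethyl-3-methylidene-3a,4,7,8,11,12,13,14,15,15a-decahydrocyclotetradeca[b]furan-2(3H)-one | C=C1C(=O)O[C@H]2C[C@@](C)(O)[C@@H](Cl)CC/C(C)=C/CC/C(C)=C/C[C@H]12 | target

**Step count and risks**

Total step count: 15. Longest linear sequence: 15 steps (from 1 or 2 through 3 to 32).

Steps most likely to fail:

1. Step 10 (Proposed new method). What may go wrong: the zinc enolate may be consumed by intermolecular aldol addition and oligomerization or by proton transfer before the 14-membered ring closes, and zinc may also insert into the C–Cl bond (loss of chemoselectivity). The fallback uses known chemistry and changes the activation mode from a metal enolate to a Lewis-acid-mediated Mukaiyama aldol addition. It sets out from 20: reductive silylation of the bromoacetyl group (Zn, Me3SiCl, TMEDA, Et2O, 0 °C, short contact) should give the regiodefined silyl enol ether methyl (3R,5E,9E,13S)-13-chloro-6,10-dimethyl-14-oxo-3-{1-[(trimethylsilyl)oxy]ethenyl}pentadeca-5,9-dienoate F1. Slow addition of F1 to TiCl4 in CH2Cl2 at −78 °C (final 0.002 M) should then close the ring onto the activated chloro ketone under the same Cornforth control, and aqueous work-up returns to the route at 23.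

2. Step 11. What may go wrong: poor facial selectivity of hydride delivery, because the tertiary carbinol forces a methyl group axial in the boron chelate and the macrocyclic conformation may override chelate control; the wrong carbinol epimer would lead to the cis-fused lactone. The fallback replaces substrate (chelate) control by catalyst control: it sets out from 23, which is reduced with catecholborane and a Corey–Bakshi–Shibata oxazaborolidine (the enantiomer matched to the (14S)-carbinol) in toluene at −40 °C. The same PPTS lactonization follows, passing through 25 and coming back to the route at 26. It makes no new compound F0.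

3. Step 5. What may go wrong: competing addition of the Grignard reagent to the imide carbonyl, or attack at the substituted allylic terminus with allylic transposition. The fallback avoids organomagnesium chemistry and sets out from 8. Stille allyl–allyl coupling with allyltributylstannane (Pd(PPh3)4, THF, 60 °C) should give methyl (3R,5E,9E)-3-[(4R)-4-benzyl-2-oxo-1,3-oxazolidine-3-carbonyl]-6,10-dimethyltetradeca-5,9,13-trienoate F2. Hydroperoxide cleavage of the auxiliary (LiOH, H2O2, then Na2SO3) gives (2R,4E,8E)-2-(2-methoxy-2-oxoethyl)-5,9-dimethyltrideca-4,8,12-trienoic acid F3. Chemoselective hydroboration of the monosubstituted alkene with 9-BBN and oxidation with NaBO3 gives (2R,4E,8E)-13-hydroxy-2-(2-methoxy-2-oxoethyl)-5,9-dimethyltrideca-4,8-dienoic acid F4, and Dess–Martin oxidation of F4 comes back to the route at 14.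

**Further compounds**

F1 | step 10 | methyl (3R,5E,9E,13S)-13-chloro-6,10-dimethyl-14-oxo-3-{1-[(trimethylsilyl)oxy]ethenyl}pentadeca-5,9-dienoate | COC(=O)C[C@@H](C/C=C(C)/CC/C=C(C)/CC[C@H](Cl)C(C)=O)C(=C)O[Si](C)(C)C
F0 | step 11 | none | none
F2 | step 5 | methyl (3R,5E,9E)-3-[(4R)-4-benzyl-2-oxo-1,3-oxazolidine-3-carbonyl]-6,10-dimethyltetradeca-5,9,13-trienoate | COC(=O)C[C@@H](C/C=C(C)/CC/C=C(C)/CCC=C)C(=O)N1[C@H](Cc2ccccc2)COC1=O
F3 | step 5 | (2R,4E,8E)-2-(2-methoxy-2-oxoethyl)-5,9-dimethyltrideca-4,8,12-trienoic acid | COC(=O)C[C@@H](C/C=C(C)/CC/C=C(C)/CCC=C)C(=O)O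
F4 | step 5 | (2R,4E,8E)-13-hydroxy-2-(2-methoxy-2-oxoethyl)-5,9-dimethyltrideca-4,8-dienoic acid | COC(=O)C[C@@H](C/C=C(C)/CC/C=C(C)/CCCCO)C(=O)O
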